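Cuts: (i) C14–C26 and C15–C16 together (cyclopentane and triene chain); (ii) C11–C12; (iii) C10–C11 plus a temporary O10–C26 lactone bond (cyclohexane); (iv) C6–C7; (v) C18=C19.
Forward: acyclic C1–C10 vinyl iodide → 1,4-addition sets C6 → the cyclohexane closes as a cis-fused β-lactone (O10–C26 is not in the target; it steers the C11 alkylation and is then cleaved by hydride) → cyclopentane and complete side chain arrive in one Pd-catalysed dienylative allene–aldehyde cyclisation → desilylation, MnO2.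
Stereochemistry: C6 from an oxazolidinone auxiliary; C10 and C11 relayed from C6 (chair aldol-lactonisation, cis ring fusion); C26 and C14 relayed from C11 in a cyclic allyl-transfer transition state; C2=C7 from anti-carbomagnesiation/iodination, C18=C19 from a Z-selective HWE, C16=C17 from the boronate.
Enabling feature: in the cyclopentane (C11–C12–C13–C14–C26) the carbinol C26 sits next to C14, whose vinyl carbon C15(=C27H2) also carries the dienyl chain (C16 onward). This 2-substituted homoallylic alcohol on spiro carbon C11 is the retron of carbometalation of a terminal allene at its central carbon followed by allylation of a tethered aldehyde.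

Key step: step 22

Remark: atom labels follow iridal numbering (C1 = CHO carbon; C2 with methyl C25; C3–C5 = hydroxypropyl chain; C6–C11 = cyclohexane, C10 = tertiary carbinol, C11 = spiro carbon; C12–C14 and C26 = cyclopentane, C26 = secondary carbinol; C15(=C27H2) to C24 = side chain; C28 = CH2OAc). TBDPS = tert-butyldiphenylsilyl, TES = triethylsilyl, Bpin = pinacolboryl.
Assumption: compounds 1, 8, 10, 20, 29, 30 and 33 are catalogue chemicals.

Step 1
Reactants: 1 hex-5-yn-2-one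
Product: 2 2-(but-3-yn-1-yl)-2-methyl-1,3-dioxolane
Conditions: HOCH2CH2OH, p-TsOH (cat.), toluene, reflux, Dean–Stark
Reagents that add atoms: ethylene glycol, OCCO
Why: Acid-catalysed ketalisation with azeotropic removal of water masks the methyl ketone (future C10) against the organometallic steps.

Step 2
Reactants: 2 2-(but-3-yn-1-yl)-2-methyl-1,3-dioxolane
Product: 4 5-(2-methyl-1,3-dioxolan-2-yl)pent-2-yn-1-ol, via lithium acetylide 3 (not isolated)
Conditions: n-BuLi, THF, −78 °C; (CH2O)n, −78 °C → rt; aq NH4Cl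
Reagents that add atoms: formaldehyde (as paraformaldehyde), C=O
Why: Hydroxymethylation of the lithium acetylide gives the propargylic alcohol (C1) that the directed carbometalation needs.

Step 3
Reactants: 4 5-(2-methyl-1,3-dioxolan-2-yl)pent-2-yn-1-ol
Product: 6 (Z)-3-iodo-2-methyl-5-(2-methyl-1,3-dioxolan-2-yl)pent-2-en-1-ol, via alkenylmagnesium chelate 5 (not isolated)
Conditions: MeMgBr (3.5 equiv), CuI (10 mol%), Et2O/THF, 0 °C → rt; then I2, −78 → 0 °C; aq NH4Cl
Reagents that add atoms: methylmagnesium bromide, C[Mg]Br; iodine, II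
Why: Copper-catalysed anti-carbomagnesiation of a 2-alkyn-1-ol delivers methyl to C2 and magnesium to C7 within a five-membered magnesium alkoxide chelate, and iodinolysis with retention should give the single (Z)-iodide, which fixes the tetrasubstituted C2=C7 geometry (C1 cis to the future C6, methyl cis to C8).

Step 4
Reactants: 6 (Z)-3-iodo-2-methyl-5-(2-methyl-1,3-dioxolan-2-yl)pent-2-en-1-ol
Product: 7 tert-butyl{[(2Z)-3-iodo-2-methyl-5-(2-methyl-1,3-dioxolan-2-yl)pent-2-en-1-yl]oxy}diphenylsilane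
Conditions: TBDPSCl, imidazole, DMF, rt
Reagents that add atoms: tert-butyl(chloro)diphenylsilane, CC(C)(C)[Si](Cl)(c1ccccc1)c1ccccc1
Why: Silylation of the primary allylic alcohol with a group that survives t-BuLi, aqueous acid and hydride.

Step 5
Reactants: 8 pent-4-en-1-ol
Product: 9 tert-butyl(pent-4-en-1-yloxy)diphenylsilane
Conditions: TBDPSCl, imidazole, DMF, rt
Reagents that add atoms: tert-butyl(chloro)diphenylsilane, CC(C)(C)[Si](Cl)(c1ccccc1)c1ccccc1
Why: Standard silylation of the primary alcohol that becomes C3–OH.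

Step 6
Reactants: 10 (R)-4-benzyloxazolidin-2-one
Product: 11 (R)-3-acryloyl-4-benzyloxazolidin-2-one
Conditions: acryloyl chloride, Et3N, LiCl, THF, −20 °C → rt
Reagents that add atoms: acryloyl chloride, C=CC(Cl)=O
Why: Mild N-acylation of the oxazolidinone under amine/LiCl conditions avoids anionic polymerisation of the acrylate.

Step 7
Reactants: 9 tert-butyl(pent-4-en-1-yloxy)diphenylsilane; 11 (R)-3-acryloyl-4-benzyloxazolidin-2-one
Product: 12 (R)-4-benzyl-3-[(E)-6-(TBDPS-oxy)hex-2-enoyl]oxazolidin-2-one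
Conditions: Hoveyda–Grubbs II (5 mol%), CH2Cl2, 40 °C, 9 in excess
Reagents that add atoms: none
Why: Cross-metathesis between an electron-poor acryloyl imide and a terminal alkene is selective for the cross product and should give the (E)-enoyl imide (C26, C11, C6–C3).

Step 8
Reactants: 7 tert-butyl{[(2Z)-3-iodo-2-methyl-5-(2-methyl-1,3-dioxolan-2-yl)pent-2-en-1-yl]oxy}diphenylsilane; 12 (R)-4-benzyl-3-[(E)-6-(TBDPS-oxy)hex-2-enoyl]oxazolidin-2-one
Product: 15 (R)-4-benzyl-3-[(S)-3-{(Z)-1-(TBDPS-oxy)-2-methyl-5-(2-methyl-1,3-dioxolan-2-yl)pent-2-en-3-yl}-6-(TBDPS-oxy)hexanoyl]oxazolidin-2-one, via alkenyllithium 13 (not isolated), via alkenylmagnesium bromide 14 (not isolated)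
Conditions: 7, t-BuLi (2.0 equiv), Et2O, −78 °C; MgBr2·OEt2, −78 → −40 °C; CuBr·SMe2 (20 mol%), 12, THF, −40 → −10 °C; aq NH4Cl
Reagents that add atoms: none
Why: Copper-catalysed 1,4-addition of an alkenyl Grignard reagent to the magnesium-chelated syn-s-cis N-enoyl oxazolidinone should occur on the face opposite the benzyl group and set C6, while the alkenyl–metal bond reacts with retention so that C6 takes the place of iodine cis to C1.

Step 9
Reactants: 15 (R)-4-benzyl-3-[(S)-3-{(Z)-1-(TBDPS-oxy)-2-methyl-5-(2-methyl-1,3-dioxolan-2-yl)pent-2-en-3-yl}-6-(TBDPS-oxy)hexanoyl]oxazolidin-2-one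
Product: 17 (S)-3-{(Z)-1-(TBDPS-oxy)-2-methyl-5-(2-methyl-1,3-dioxolan-2-yl)pent-2-en-3-yl}-6-(TBDPS-oxy)hexanoic acid, via peroxy acid 16 (not isolated)
Conditions: LiOH, H2O2, THF/H2O, 0 °C; then Na2SO3; HCl to pH 3
Reagents that add atoms: hydrogen peroxide (as lithium hydroperoxide), OO
Why: Lithium hydroperoxide attacks the exocyclic imide carbonyl selectively and sulfite reduces the peroxy acid, which releases the acid and the recoverable auxiliary without touching C6.

Step 10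
Reactants: 17 (S)-3-{(Z)-1-(TBDPS-oxy)-2-methyl-5-(2-methyl-1,3-dioxolan-2-yl)pent-2-en-3-yl}-6-(TBDPS-oxy)hexanoic acid
Product: 18 (S)-3-[(Z)-1-(TBDPS-oxy)-2-methyl-6-oxohept-2-en-3-yl]-6-(TBDPS-oxy)hexanoic acid
Conditions: PPTS (cat.), acetone/H2O (4:1), 55 °C
Reagents that add atoms: water, O
Why: Mild acid hydrolysis of the dioxolane frees the methyl ketone (C10) while the TBDPS ethers and the tetrasubstituted alkene are stable.

Step 11
Reactants: 18 (S)-3-[(Z)-1-(TBDPS-oxy)-2-methyl-6-oxohept-2-en-3-yl]-6-(TBDPS-oxy)hexanoic acid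
Product: 19 (1R,2S,6S)-6-methyl-2-[3-(TBDPS-oxy)propyl]-3-[(Z)-1-(TBDPS-oxy)propan-2-ylidene]-7-oxabicyclo[4.2.0]octan-8-one
Conditions: 2-bromo-1-propylpyridinium triflate (1.5 equiv), 4-pyrrolidinopyridine (1.5 equiv), i-Pr2NEt (3 equiv), CH2Cl2, rt, slow addition of 18
Reagents that add atoms: none
Why: Nucleophile-catalysed aldol-lactonisation (acid activation, acylammonium enolate, aldol onto the methyl ketone, lactonisation) closes the cyclohexane as a necessarily cis-fused β-lactone, and a chair transition state with the C5 chain axial (A1,3 strain against the Z-CH2OSi group on C2) and the C10 methyl equatorial should place the new C10–O and C11–C26 bonds on the face of the C5 chain.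

Step 12
Reactants: 20 but-3-yn-1-ol
Product: 22 penta-3,4-dien-1-ol, via Mannich base 21 (not isolated)
Conditions: (CH2O)n, CuI, i-Pr2NH, 1,4-dioxane, reflux
Reagents that add atoms: formaldehyde (as paraformaldehyde), C=O
Why: Crabbé homologation, in which a copper-mediated Mannich reaction of the terminal alkyne is followed by hydride transfer and elimination of the imine, converts the alkyne into the terminal allene.

Step 13
Reactants: 22 penta-3,4-dien-1-ol
Product: 23 penta-3,4-dien-1-yl trifluoromethanesulfonate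
Conditions: Tf2O, 2,6-lutidine, CH2Cl2, −78 °C, used at once
Reagents that add atoms: trifluoromethanesulfonic anhydride, O=S(=O)(OS(=O)(=O)C(F)(F)F)C(F)(F)F
Why: Triflation of the primary alcohol gives an electrophile reactive enough to alkylate a hindered enolate at low temperature.

Step 14
Reactants: 19 (1R,2S,6S)-6-methyl-2-[3-(TBDPS-oxy)propyl]-3-[(Z)-1-(TBDPS-oxy)propan-2-ylidene]-7-oxabicyclo[4.2.0]octan-8-one; 23 penta-3,4-dien-1-yl trifluoromethanesulfonate
Product: 25 (1R,2R,6S)-6-methyl-1-(penta-3,4-dien-1-yl)-2-[3-(TBDPS-oxy)propyl]-3-[(Z)-1-(TBDPS-oxy)propan-2-ylidene]-7-oxabicyclo[4.2.0]octan-8-one, via lithium enolate 24 (not isolated)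
Conditions: LDA, THF, −78 °C; 23, DMPU, −78 → −50 °C
Reagents that add atoms: none
Why: In this alkylation of a β-lactone enolate C11 is a ring-fusion atom, so the electrophile can only enter cis to the C10 methyl (a trans-fused oxetanone on the six-membered ring being far too strained), which fixes the quaternary centre with C12 anti and C26 syn to the C10 oxygen.

Step 15
Reactants: 25 (1R,2R,6S)-6-methyl-1-(penta-3,4-dien-1-yl)-2-[3-(TBDPS-oxy)propyl]-3-[(Z)-1-(TBDPS-oxy)propan-2-ylidene]-7-oxabicyclo[4.2.0]octan-8-one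
Product: 26 (1S,2S,3R)-2-(hydroxymethyl)-1-methyl-2-(penta-3,4-dien-1-yl)-3-[3-(TBDPS-oxy)propyl]-4-[(Z)-1-(TBDPS-oxy)propan-2-ylidene]cyclohexan-1-ol
Conditions: LiAlH4, Et2O, 0 °C
Reagents that add atoms: none
Why: Hydride reduction opens the β-lactone by acyl cleavage to the 1,3-diol and so removes the temporary O10–C26 bond, while allene, silyl ethers and the tetrasubstituted alkene are inert.

Step 16
Reactants: 26 (1S,2S,3R)-2-(hydroxymethyl)-1-methyl-2-(penta-3,4-dien-1-yl)-3-[3-(TBDPS-oxy)propyl]-4-[(Z)-1-(TBDPS-oxy)propan-2-ylidene]cyclohexan-1-ol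
Product: 27 (1R,2S,6R)-2-hydroxy-2-methyl-1-(penta-3,4-dien-1-yl)-6-[3-(TBDPS-oxy)propyl]-5-[(Z)-1-(TBDPS-oxy)propan-2-ylidene]cyclohexane-1-carbaldehyde
Conditions: TEMPO (10 mol%), PhI(OAc)2, CH2Cl2, rt
Reagents that add atoms: none
Why: Oxoammonium oxidation converts only the primary neopentyl alcohol into the non-enolisable aldehyde C26 and leaves the tertiary C10 alcohol untouched.

Step 17
Reactants: 27 (1R,2S,6R)-2-hydroxy-2-methyl-1-(penta-3,4-dien-1-yl)-6-[3-(TBDPS-oxy)propyl]-5-[(Z)-1-(TBDPS-oxy)propan-2-ylidene]cyclohexane-1-carbaldehyde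
Product: 28 (1R,2S,6R)-2-methyl-1-(penta-3,4-dien-1-yl)-6-[3-(TBDPS-oxy)propyl]-5-[(Z)-1-(TBDPS-oxy)propan-2-ylidene]-2-(triethylsilyloxy)cyclohexane-1-carbaldehyde
Conditions: TESOTf, 2,6-lutidine, CH2Cl2, −78 → 0 °C
Reagents that add atoms: triethylsilyl trifluoromethanesulfonate, CC[Si](CC)(CC)OS(=O)(=O)C(F)(F)F
Why: Silyl triflate silylation of the tertiary alcohol blocks retro-aldol cleavage and removes a chelating group next to the aldehyde before the key step.

Step 18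
Reactants: 29 methyl 2-[bis(2,2,2-trifluoroethoxy)phosphoryl]acetate; 30 5-bromo-2-methylpent-2-ene
Product: 32 methyl 2-[bis(2,2,2-trifluoroethoxy)phosphoryl]-6-methylhept-5-enoate, via sodium phosphonate enolate 31 (not isolated)
Conditions: NaH, DMF, 0 °C; 30, NaI (cat.), 50 °C
Reagents that add atoms: none
Why: C-alkylation of the stabilised phosphonoacetate anion by the primary homoprenyl bromide (iodide-assisted SN2) installs C20–C24.

Step 19
Reactants: 32 methyl 2-[bis(2,2,2-trifluoroethoxy)phosphoryl]-6-methylhept-5-enoate; 33 (E)-3-(4,4,5,5-tetramethyl-1,3,2-dioxaborolan-2-yl)prop-2-enal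
Product: 35 methyl (2Z,4E)-2-(4-methylpent-3-en-1-yl)-5-(pinacolboryl)penta-2,4-dienoate, via potassium phosphonate enolate 34 (not isolated)
Conditions: KHMDS, 18-crown-6, THF, −78 °C; then 33
Reagents that add atoms: none
Why: Still–Gennari olefination with the electron-poor bis(trifluoroethyl) phosphonate under dissociating conditions should give the (Z)-trisubstituted enoate (ester carbon C28 cis to C17), while the E C16=C17 bond is carried in from the boryl acrolein.

Step 20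
Reactants: 35 methyl (2Z,4E)-2-(4-methylpent-3-en-1-yl)-5-(pinacolboryl)penta-2,4-dienoate
Product: 36 (2Z,4E)-2-(4-methylpent-3-en-1-yl)-5-(pinacolboryl)penta-2,4-dien-1-ol
Conditions: DIBAL-H, CH2Cl2, −78 °C; Rochelle salt
Reagents that add atoms: none
Why: DIBAL-H reduces the conjugated ester to the allylic alcohol at low temperature without attacking the pinacol boronate or the alkenes.

Step 21
Reactants: 36 (2Z,4E)-2-(4-methylpent-3-en-1-yl)-5-(pinacolboryl)penta-2,4-dien-1-ol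
Product: 37 (2Z,4E)-2-(4-methylpent-3-en-1-yl)-5-(pinacolboryl)penta-2,4-dien-1-yl acetate
Conditions: Ac2O, pyridine, DMAP (cat.), CH2Cl2, 0 °C
Reagents that add atoms: acetic anhydride, CC(=O)OC(C)=O
Why: Acylation of the primary allylic alcohol installs the C28 acetate of the target before the fragment union.

Step 22
Reactants: 28 (1R,2S,6R)-2-methyl-1-(penta-3,4-dien-1-yl)-6-[3-(TBDPS-oxy)propyl]-5-[(Z)-1-(TBDPS-oxy)propan-2-ylidene]-2-(triethylsilyloxy)cyclohexane-1-carbaldehyde; 37 (2Z,4E)-2-(4-methylpent-3-en-1-yl)-5-(pinacolboryl)penta-2,4-dien-1-yl acetate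
Product: 38 (1R,2S,5S,6S,10R)-2-[(3E,5Z)-6-(acetoxymethyl)-10-methylundeca-1,3,5,9-tetraen-2-yl]-6-methyl-10-[3-(TBDPS-oxy)propyl]-9-[(Z)-1-(TBDPS-oxy)propan-2-ylidene]-6-(triethylsilyloxy)spiro[4.5]decan-1-ol
Conditions: 37 (1.5 equiv), Pd(OAc)2 (10 mol%), 2,2′-bipyridine (12 mol%), KHCO3, 1,4-dioxane/H2O (10:1), 45 °C
Reagents that add atoms: none
Why: Transmetalation of the dienyl boronate to Pd(II) and syn-carbopalladation of the terminal allene place the dienyl group on the central carbon C15 and give a π-allylpalladium(II) species (C14–C15–C27), whose η1 form (Pd on C27) adds through C14 to the tethered aldehyde C26 in a closed six-membered transition state before protonolysis of the Pd alkoxide returns Pd(II); the closest known reaction type is the Pd(II)-catalysed organoboron/allene/aldehyde coupling (arylative cyclisation of allenyl aldehydes), with the Ni/organozinc variant equally established. The cyclopentane (C11–C12–C13–C14–C26) closes by intramolecular γ-allylation of the aldehyde, a five-ring closure annulated to the cyclic allyl-transfer transition state. C26–OH and the C14 substituent should emerge cis because O and C15 both belong to that cis-fused six-membered transition state. The face of C26 is set by spiro centre C11: the metal-bound carbonyl oxygen should turn away from quaternary C10 (Me, OTES) towards C6–H, so that OH and side chain end syn to C6. The step needs chemoselectivity for the single aldehyde and delivery of the dienyl group to C15, secured by the intramolecular five-ring closure and the inherent central-carbon selectivity of allene carbopalladation; the E geometry of C16=C17 is carried over from the boronate, and the phosphine-free Pd(II) cycle avoids Pd(0), which would ionise the dienylic acetate.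

Step 23
Reactants: 38 (1R,2S,5S,6S,10R)-2-[(3E,5Z)-6-(acetoxymethyl)-10-methylundeca-1,3,5,9-tetraen-2-yl]-6-methyl-10-[3-(TBDPS-oxy)propyl]-9-[(Z)-1-(TBDPS-oxy)propan-2-ylidene]-6-(triethylsilyloxy)spiro[4.5]decan-1-ol
Product: 39 (1R,2S,5S,6S,10R)-2-[(3E,5Z)-6-(acetoxymethyl)-10-methylundeca-1,3,5,9-tetraen-2-yl]-10-(3-hydroxypropyl)-9-[(Z)-1-hydroxypropan-2-ylidene]-6-methylspiro[4.5]decane-1,6-diol
Conditions: TBAF/AcOH (1:1), THF, 0 °C → rt
Reagents that add atoms: none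
Why: Fluoride cleaves the two TBDPS ethers and the TES ether, and the acetic acid buffer keeps the medium non-basic so that the acetate should neither migrate nor hydrolyse.

Step 24
Reactants: 39 (1R,2S,5S,6S,10R)-2-[(3E,5Z)-6-(acetoxymethyl)-10-methylundeca-1,3,5,9-tetraen-2-yl]-10-(3-hydroxypropyl)-9-[(Z)-1-hydroxypropan-2-ylidene]-6-methylspiro[4.5]decane-1,6-diol
Product: 40 CNP0205332.1, (Z)-2-[(1R,2S,5S,6S,10R)-2-{(3E,5Z)-6-(acetoxymethyl)-10-methylundeca-1,3,5,9-tetraen-2-yl}-1,6-dihydroxy-10-(3-hydroxypropyl)-6-methylspiro[4.5]decan-9-ylidene]propanal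
Conditions: MnO2 (activated), CH2Cl2, rt
Reagents that add atoms: none
Why: MnO2 oxidises only the allylic primary alcohol at C1 to the enal with retention of the C2=C7 geometry, since the saturated primary (C3), homoallylic secondary (C26) and tertiary (C10) alcohols are not substrates.

Compound list
1 | hex-5-yn-2-one | CC(=O)CCC#C | starting material
2 | 2-(but-3-yn-1-yl)-2-methyl-1,3-dioxolane | CC1(CCC#C)OCCO1 | intermediate
3 | lithium acetylide of 2 | [Li]C#CCCC1(C)OCCO1 | intermediate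
4 | 5-(2-methyl-1,3-dioxolan-2-yl)pent-2-yn-1-ol | OCC#CCCC1(C)OCCO1 | intermediate
5 | (Z)-alkenylmagnesium chelate (bromomagnesium alkoxide, Mg on C7 cis to CH2O) | Br[Mg]/C(=C(/C)CO[Mg]Br)CCC1(C)OCCO1 | intermediate
6 | (Z)-3-iodo-2-methyl-5-(2-methyl-1,3-dioxolan-2-yl)pent-2-en-1-ol | I/C(=C(/C)CO)CCC1(C)OCCO1 | intermediate
7 | tert-butyl{[(2Z)-3-iodo-2-methyl-5-(2-methyl-1,3-dioxolan-2-yl)pent-2-en-1-yl]oxy}diphenylsilane | I/C(=C(/C)CO[Si](c1ccccc1)(c1ccccc1)C(C)(C)C)CCC1(C)OCCO1 | intermediate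
8 | pent-4-en-1-ol | C=CCCCO | starting material
9 | tert-butyl(pent-4-en-1-yloxy)diphenylsilane | C=CCCCO[Si](c1ccccc1)(c1ccccc1)C(C)(C)C | intermediate
10 | (R)-4-benzyloxazolidin-2-one | O=C1N[C@H](Cc2ccccc2)CO1 | starting material
11 | (R)-3-acryloyl-4-benzyloxazolidin-2-one | C=CC(=O)N1[C@H](Cc2ccccc2)COC1=O | intermediate
12 | (R)-4-benzyl-3-[(E)-6-(TBDPS-oxy)hex-2-enoyl]oxazolidin-2-one | O=C(/C=C/CCCO[Si](c1ccccc1)(c1ccccc1)C(C)(C)C)N1[C@H](Cc2ccccc2)COC1=O | intermediate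
13 | alkenyllithium from 7 (Li in place of I) | [Li]/C(=C(/C)CO[Si](c1ccccc1)(c1ccccc1)C(C)(C)C)CCC1(C)OCCO1 | intermediate
14 | alkenylmagnesium bromide from 7 (MgBr in place of I) | Br[Mg]/C(=C(/C)CO[Si](c1ccccc1)(c1ccccc1)C(C)(C)C)CCC1(C)OCCO1 | intermediate
15 | (R)-4-benzyl-3-[(S)-3-{(Z)-1-(TBDPS-oxy)-2-methyl-5-(2-methyl-1,3-dioxolan-2-yl)pent-2-en-3-yl}-6-(TBDPS-oxy)hexanoyl]oxazolidin-2-one | O=C(C[C@H](CCCO[Si](c1ccccc1)(c1ccccc1)C(C)(C)C)/C(=C(/C)CO[Si](c1ccccc1)(c1ccccc1)C(C)(C)C)CCC1(C)OCCO1)N1[C@H](Cc2ccccc2)COC1=O | intermediate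
16 | peroxy acid corresponding to 17 | OOC(=O)C[C@H](CCCO[Si](c1ccccc1)(c1ccccc1)C(C)(C)C)/C(=C(/C)CO[Si](c1ccccc1)(c1ccccc1)C(C)(C)C)CCC1(C)OCCO1 | intermediate
17 | (S)-3-{(Z)-1-(TBDPS-oxy)-2-methyl-5-(2-methyl-1,3-dioxolan-2-yl)pent-2-en-3-yl}-6-(TBDPS-oxy)hexanoic acid | OC(=O)C[C@H](CCCO[Si](c1ccccc1)(c1ccccc1)C(C)(C)C)/C(=C(/C)CO[Si](c1ccccc1)(c1ccccc1)C(C)(C)C)CCC1(C)OCCO1 | intermediate
18 | (S)-3-[(Z)-1-(TBDPS-oxy)-2-methyl-6-oxohept-2-en-3-yl]-6-(TBDPS-oxy)hexanoic acid | OC(=O)C[C@H](CCCO[Si](c1ccccc1)(c1ccccc1)C(C)(C)C)/C(=C(/C)CO[Si](c1ccccc1)(c1ccccc1)C(C)(C)C)CCC(C)=O | intermediate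
19 | (1R,2S,6S)-6-methyl-2-[3-(TBDPS-oxy)propyl]-3-[(Z)-1-(TBDPS-oxy)propan-2-ylidene]-7-oxabicyclo[4.2.0]octan-8-one | O=C1[C@@H]2[C@H](CCCO[Si](c3ccccc3)(c3ccccc3)C(C)(C)C)/C(=C(/C)CO[Si](c3ccccc3)(c3ccccc3)C(C)(C)C)CC[C@]2(C)O1 | intermediate
20 | but-3-yn-1-ol | C#CCCO | starting material
21 | 5-(diisopropylamino)pent-3-yn-1-ol | CC(C)N(CC#CCCO)C(C)C | intermediate
22 | penta-3,4-dien-1-ol | C=C=CCCO | intermediate
23 | penta-3,4-dien-1-yl trifluoromethanesulfonate | C=C=CCCOS(=O)(=O)C(F)(F)F | intermediate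
24 | lithium enolate of 19 | [Li]OC1=C2[C@H](CCCO[Si](c3ccccc3)(c3ccccc3)C(C)(C)C)/C(=C(/C)CO[Si](c3ccccc3)(c3ccccc3)C(C)(C)C)CC[C@]2(C)O1 | intermediate
25 | (1R,2R,6S)-6-methyl-1-(penta-3,4-dien-1-yl)-2-[3-(TBDPS-oxy)propyl]-3-[(Z)-1-(TBDPS-oxy)propan-2-ylidene]-7-oxabicyclo[4.2.0]octan-8-one | O=C1[C@]2(CCC=C=C)[C@H](CCCO[Si](c3ccccc3)(c3ccccc3)C(C)(C)C)/C(=C(/C)CO[Si](c3ccccc3)(c3ccccc3)C(C)(C)C)CC[C@]2(C)O1 | intermediate
26 | (1S,2S,3R)-2-(hydroxymethyl)-1-methyl-2-(penta-3,4-dien-1-yl)-3-[3-(TBDPS-oxy)propyl]-4-[(Z)-1-(TBDPS-oxy)propan-2-ylidene]cyclohexan-1-ol | OC[C@]1(CCC=C=C)[C@H](CCCO[Si](c2ccccc2)(c2ccccc2)C(C)(C)C)/C(=C(/C)CO[Si](c2ccccc2)(c2ccccc2)C(C)(C)C)CC[C@]1(C)O | intermediate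
27 | (1R,2S,6R)-2-hydroxy-2-methyl-1-(penta-3,4-dien-1-yl)-6-[3-(TBDPS-oxy)propyl]-5-[(Z)-1-(TBDPS-oxy)propan-2-ylidene]cyclohexane-1-carbaldehyde | O=C[C@]1(CCC=C=C)[C@H](CCCO[Si](c2ccccc2)(c2ccccc2)C(C)(C)C)/C(=C(/C)CO[Si](c2ccccc2)(c2ccccc2)C(C)(C)C)CC[C@]1(C)O | intermediate
28 | (1R,2S,6R)-2-methyl-1-(penta-3,4-dien-1-yl)-6-[3-(TBDPS-oxy)propyl]-5-[(Z)-1-(TBDPS-oxy)propan-2-ylidene]-2-(triethylsilyloxy)cyclohexane-1-carbaldehyde | O=C[C@]1(CCC=C=C)[C@H](CCCO[Si](c2ccccc2)(c2ccccc2)C(C)(C)C)/C(=C(/C)CO[Si](c2ccccc2)(c2ccccc2)C(C)(C)C)CC[C@]1(C)O[Si](CC)(CC)CC | intermediate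
29 | methyl 2-[bis(2,2,2-trifluoroethoxy)phosphoryl]acetate | COC(=O)CP(=O)(OCC(F)(F)F)OCC(F)(F)F | starting material
30 | 5-bromo-2-methylpent-2-ene | CC(C)=CCCBr | starting material
31 | sodium enolate of 29 | [Na+].COC(=O)[CH-]P(=O)(OCC(F)(F)F)OCC(F)(F)F | intermediate
32 | methyl 2-[bis(2,2,2-trifluoroethoxy)phosphoryl]-6-methylhept-5-enoate | COC(=O)C(CCC=C(C)C)P(=O)(OCC(F)(F)F)OCC(F)(F)F | intermediate
33 | (E)-3-(4,4,5,5-tetramethyl-1,3,2-dioxaborolan-2-yl)prop-2-enal | O=C/C=C/B1OC(C)(C)C(C)(C)O1 | starting material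
34 | potassium enolate of 32 | [K+].COC(=O)[C-](CCC=C(C)C)P(=O)(OCC(F)(F)F)OCC(F)(F)F | intermediate
35 | methyl (2Z,4E)-2-(4-methylpent-3-en-1-yl)-5-(pinacolboryl)penta-2,4-dienoate | CC1(C)OB(/C=C/C=C(/CCC=C(C)C)C(=O)OC)OC1(C)C | intermediate
36 | (2Z,4E)-2-(4-methylpent-3-en-1-yl)-5-(pinacolboryl)penta-2,4-dien-1-ol | CC1(C)OB(/C=C/C=C(/CCC=C(C)C)CO)OC1(C)C | intermediate
37 | (2Z,4E)-2-(4-methylpent-3-en-1-yl)-5-(pinacolboryl)penta-2,4-dien-1-yl acetate | CC1(C)OB(/C=C/C=C(/CCC=C(C)C)COC(C)=O)OC1(C)C | intermediate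
38 | (1R,2S,5S,6S,10R)-2-[(3E,5Z)-6-(acetoxymethyl)-10-methylundeca-1,3,5,9-tetraen-2-yl]-6-methyl-10-[3-(TBDPS-oxy)propyl]-9-[(Z)-1-(TBDPS-oxy)propan-2-ylidene]-6-(triethylsilyloxy)spiro[4.5]decan-1-ol | C=C(/C=C/C=C(/CCC=C(C)C)COC(C)=O)[C@@H]1CC[C@]2([C@H](CCCO[Si](c3ccccc3)(c3ccccc3)C(C)(C)C)/C(=C(/C)CO[Si](c3ccccc3)(c3ccccc3)C(C)(C)C)CC[C@]2(C)O[Si](CC)(CC)CC)[C@@H]1O | intermediate
39 | (1R,2S,5S,6S,10R)-2-[(3E,5Z)-6-(acetoxymethyl)-10-methylundeca-1,3,5,9-tetraen-2-yl]-10-(3-hydroxypropyl)-9-[(Z)-1-hydroxypropan-2-ylidene]-6-methylspiro[4.5]decane-1,6-diol | C=C(/C=C/C=C(/CCC=C(C)C)COC(C)=O)[C@@H]1CC[C@]2([C@H](CCCO)/C(=C(/C)CO)CC[C@]2(C)O)[C@@H]1O | intermediate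
40 | CNP0205332.1, (Z)-2-[(1R,2S,5S,6S,10R)-2-{(3E,5Z)-6-(acetoxymethyl)-10-methylundeca-1,3,5,9-tetraen-2-yl}-1,6-dihydroxy-10-(3-hydroxypropyl)-6-methylspiro[4.5]decan-9-ylidene]propanal | C=C(/C=C/C=C(/CCC=C(C)C)COC(C)=O)[C@@H]1CC[C@]2([C@H](CCCO)/C(=C(/C)C=O)CC[C@]2(C)O)[C@@H]1O | target

Total step count: 24. Longest linear sequence: 15 steps (steps 1–4, 8–11, 14–17, 22–24).

Steps most likely to fail, with fallbacks

Step 22. Transmetalation of the hindered dienyl pinacol boronate may be slow relative to protodeboronation. Any Pd(0) that accumulates may ionise the dienylic acetate. The facial bias at C26 set by C11 may be insufficient, and the cis relation, although expected from the closed transition state, is not guaranteed. The fallback separates ring closure from chain attachment and sets out from aldehyde 28. Copper-catalysed borylative cyclisation (B2pin2, CuCl/IMes·HCl, NaOt-Bu, MeOH, THF, rt) proceeds by borylcupration of the allene at C15 and addition of the resulting 2-boryl-allylcopper to C26, and should give (1R,2S,5S,6S,10R)-6-methyl-2-[1-(pinacolboryl)vinyl]-10-[3-(TBDPS-oxy)propyl]-9-[(Z)-1-(TBDPS-oxy)propan-2-ylidene]-6-(triethylsilyloxy)spiro[4.5]decan-1-ol F1. In parallel, boronate 37 is converted by iododeboronation with retention (NIS, MeCN) into (2Z,4E)-5-iodo-2-(4-methylpent-3-en-1-yl)penta-2,4-dien-1-yl acetate F2. A room-temperature Suzuki coupling of F1 with F2 (Pd(dppf)Cl2, aq K3PO4, THF) then forms C15–C16 and comes back to the route at 38.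

Step 14. The strained lactone enolate may decompose (β-elimination or ketene extrusion) faster than it is alkylated by an unactivated primary electrophile, and the triflate may eliminate to a vinylallene. The fallback replaces the lactone enolate by a chelated dianion and sets out from β-lactone 19. Methanolysis (NaOMe, MeOH, 0 °C) should give methyl (1R,2S,6S)-2-hydroxy-2-methyl-6-[3-(TBDPS-oxy)propyl]-5-[(Z)-1-(TBDPS-oxy)propan-2-ylidene]cyclohexane-1-carboxylate F3. Alcohol 22 is converted (I2, PPh3, imidazole) into 5-iodopenta-1,2-diene F4. Fráter–Seebach alkylation of the dianion of F3 (LDA 2.2 equiv, THF/HMPA, −78 → −20 °C) with F4 should give methyl (1R,2S,6R)-2-hydroxy-2-methyl-1-(penta-3,4-dien-1-yl)-6-[3-(TBDPS-oxy)propyl]-5-[(Z)-1-(TBDPS-oxy)propan-2-ylidene]cyclohexane-1-carboxylate F5, because the electrophile should enter anti to the axial alkoxide and the axial C5 chain. LiAlH4 reduction of F5 comes back to the route at diol 26.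

Step 8. Transfer of the fully substituted alkenyl group from copper to the enoyl imide may be sluggish, leading to protonated alkene, or the facial selectivity may erode. The fallback interchanges nucleophile and acceptor and sets out from vinyl iodide 7. Heck coupling (Pd(OAc)2, Bu4NCl, NaHCO3, DMF, 60 °C) with 3-acryloyl-4-benzyloxazolidin-2-one F6, made as in step 6 from 4-benzyloxazolidin-2-one (enantiomer chosen for the required C6 configuration), should give 4-benzyl-3-[(2E,4Z)-6-(TBDPS-oxy)-5-methyl-4-[2-(2-methyl-1,3-dioxolan-2-yl)ethyl]hexa-2,4-dienoyl]oxazolidin-2-one F7. Copper-catalysed 1,4-addition (CuBr·SMe2, THF, −40 °C) of 3-(TBDPS-oxy)propylmagnesium bromide F8, made from the commercial bromide and magnesium, then installs C3–C5 at C6 and should give 4-benzyl-3-[(S)-3-{(Z)-1-(TBDPS-oxy)-2-methyl-5-(2-methyl-1,3-dioxolan-2-yl)pent-2-en-3-yl}-6-(TBDPS-oxy)hexanoyl]oxazolidin-2-one F9. The C6 configuration is the same as in 15, with the face set by the auxiliary enantiomer, and 1,6-addition is blocked by the fully substituted C2. Cleavage of F9 with LiOH/H2O2 comes back to the route at acid 17.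

Further compounds
F1 | step 22 | (1R,2S,5S,6S,10R)-6-methyl-2-[1-(pinacolboryl)vinyl]-10-[3-(TBDPS-oxy)propyl]-9-[(Z)-1-(TBDPS-oxy)propan-2-ylidene]-6-(triethylsilyloxy)spiro[4.5]decan-1-ol | C=C(B1OC(C)(C)C(C)(C)O1)[C@@H]1CC[C@]2([C@H](CCCO[Si](c3ccccc3)(c3ccccc3)C(C)(C)C)/C(=C(/C)CO[Si](c3ccccc3)(c3ccccc3)C(C)(C)C)CC[C@]2(C)O[Si](CC)(CC)CC)[C@@H]1O
F2 | step 22 | (2Z,4E)-5-iodo-2-(4-methylpent-3-en-1-yl)penta-2,4-dien-1-yl acetate | I/C=C/C=C(/CCC=C(C)C)COC(C)=O
F3 | step 14 | methyl (1R,2S,6S)-2-hydroxy-2-methyl-6-[3-(TBDPS-oxy)propyl]-5-[(Z)-1-(TBDPS-oxy)propan-2-ylidene]cyclohexane-1-carboxylate | COC(=O)[C@@H]1[C@H](CCCO[Si](c2ccccc2)(c2ccccc2)C(C)(C)C)/C(=C(/C)CO[Si](c2ccccc2)(c2ccccc2)C(C)(C)C)CC[C@]1(C)O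
F4 | step 14 | 5-iodopenta-1,2-diene | C=C=CCCI
F5 | step 14 | methyl (1R,2S,6R)-2-hydroxy-2-methyl-1-(penta-3,4-dien-1-yl)-6-[3-(TBDPS-oxy)propyl]-5-[(Z)-1-(TBDPS-oxy)propan-2-ylidene]cyclohexane-1-carboxylate | COC(=O)[C@]1(CCC=C=C)[C@H](CCCO[Si](c2ccccc2)(c2ccccc2)C(C)(C)C)/C(=C(/C)CO[Si](c2ccccc2)(c2ccccc2)C(C)(C)C)CC[C@]1(C)O
F6 | step 8 | 3-acryloyl-4-benzyloxazolidin-2-one (one enantiomer; the auxiliary is drawn without its configuration in F6, F7 and F9) | C=CC(=O)N1C(Cc2ccccc2)COC1=O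
F7 | step 8 | 4-benzyl-3-[(2E,4Z)-6-(TBDPS-oxy)-5-methyl-4-[2-(2-methyl-1,3-dioxolan-2-yl)ethyl]hexa-2,4-dienoyl]oxazolidin-2-one | O=C(/C=C/C(=C(/C)CO[Si](c1ccccc1)(c1ccccc1)C(C)(C)C)CCC1(C)OCCO1)N1C(Cc2ccccc2)COC1=O
F8 | step 8 | 3-(TBDPS-oxy)propylmagnesium bromide | Br[Mg]CCCO[Si](c1ccccc1)(c1ccccc1)C(C)(C)C
F9 | step 8 | 4-benzyl-3-[(S)-3-{(Z)-1-(TBDPS-oxy)-2-methyl-5-(2-methyl-1,3-dioxolan-2-yl)pent-2-en-3-yl}-6-(TBDPS-oxy)hexanoyl]oxazolidin-2-one | O=C(C[C@H](CCCO[Si](c1ccccc1)(c1ccccc1)C(C)(C)C)/C(=C(/C)CO[Si](c1ccccc1)(c1ccccc1)C(C)(C)C)CCC1(C)OCCO1)N1C(Cc2ccccc2)COC1=O
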